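**Retrosynthetic overview** (target numbering: C1 = quaternary carbon, C2 = CH(OAc), C3 = CH(OBz), C4=C5, C6 = CH(OH))
1. The three esters and two free hydroxyls are set last on cyclohexene acid 13, in which the CH2OBz carbon is a carboxyl group, O1 and O3 are 2-naphthylmethyl (NAP) ethers, O6 is a 4-methoxyphenyl ether and O2 is free.
2. In 13 the sequence carboxyl–C1–C6–C5=C4 is a γ,δ-unsaturated, α-oxygenated acid, the retron of an Ireland–Claisen rearrangement, which creates the C1–C6 bond and the C4=C5 double bond in one step.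
3. The enabling feature lies in precursor 9, an oxan-2-one (δ-lactone): ring oxygen O1 sits on C6, which carries an (E)-2-aryloxyvinyl arm, so O1–C6–CH=CH(OAr) is an allyl ester whose α-carbon is C3 of the same ring. C3 and C6 are tied 1,4 by C4–C5, so the [3,3] shift opens the lactone as it closes the carbocycle.
4. Lactone 9 comes from 1,2-O-isopropylidene-α-D-glucofuranose: glucose C3 and C4 are kept, C2 is the stereocentre that is transferred, C5 becomes the enolate carbon, C1 is methylenated and turned into the E enol ether, and C6 is oxidised to the lactone carbonyl.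
5. Ring order: furanose (starting material, opened in step 4) → oxan-2-one (step 5) → cyclohexene (step 8).

Key step: step 8

Remark: NAP = 2-naphthylmethyl, Ar = 4-methoxyphenyl; 4 and 6 are anomeric mixtures, which does not matter because that carbon is opened in step 4 and oxidised in step 5.

**Step 1**
Reactants: 1 1,2-O-isopropylidene-α-D-glucofuranose
Product: 2 1,2-O-isopropylidene-6-O-trityl-α-D-glucofuranose
Conditions: Ph3CCl (1.1 equiv), pyridine, DMAP (cat.), CH2Cl2, rt
Reagents that add atoms: trityl chloride, ClC(c1ccccc1)(c1ccccc1)c1ccccc1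
Why: Selective tritylation, because the bulky chloride reacts only with the primary 6-hydroxyl and leaves O3 and O5 free; no stereocentre is touched.

**Step 2**
Reactants: 2 1,2-O-isopropylidene-6-O-trityl-α-D-glucofuranose
Product: 3 1,2-O-isopropylidene-3,5-di-O-(2-naphthylmethyl)-6-O-trityl-α-D-glucofuranose
Conditions: NaH (2.6 equiv), 2-(bromomethyl)naphthalene (2.4 equiv), Bu4NI (cat.), DMF, 0 °C → rt
Reagents that add atoms: 2-(bromomethyl)naphthalene, BrCc1ccc2ccccc2c1
Why: Williamson etherification of both secondary alkoxides installs the NAP ethers that later serve as the α-alkoxy group of the Claisen substrate (O5) and as the mask of the future allylic benzoate oxygen (O3), since they resist acid, base and hydride and leave with DDQ.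

**Step 3**
Reactants: 3 1,2-O-isopropylidene-3,5-di-O-(2-naphthylmethyl)-6-O-trityl-α-D-glucofuranose
Product: 4 3,5-di-O-(2-naphthylmethyl)-D-glucofuranose (anomeric mixture)
Conditions: 1 M aq. H2SO4/1,4-dioxane (1:3), 75 °C
Reagents that add atoms: none
Why: Acid hydrolysis should cleave the trityl ether and the 1,2-acetal in one operation while the arylmethyl ethers survive, and the product stays a furanose because O5 is blocked.

**Step 4**
Reactants: 4 3,5-di-O-(2-naphthylmethyl)-D-glucofuranose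
Product: 5 1,2-dideoxy-4,6-di-O-(2-naphthylmethyl)-D-gluco-hept-1-enitol
Conditions: Ph3PCH3Br (6 equiv), KOtBu (5.8 equiv), THF, 0 °C → 45 °C
Reagents that add atoms: methyltriphenylphosphonium bromide, C[P+](c1ccccc1)(c1ccccc1)c1ccccc1.[Br-]
Why: Wittig methylenation of the open-chain form of the lactol gives the terminal alkene and frees O4 of the sugar, and the alkoxide next to the aldehyde carbon should suppress enolisation so that the stereocentres are kept.

**Step 5**
Reactants: 5 1,2-dideoxy-4,6-di-O-(2-naphthylmethyl)-D-gluco-hept-1-enitol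
Product: 7 (3S,4S,5S,6S)-6-ethenyl-4-hydroxy-3,5-bis(naphthalen-2-ylmethoxy)oxan-2-one, via lactol 6 (not isolated)
Conditions: TEMPO (0.2 equiv), PhI(OAc)2 (2.5 equiv), CH2Cl2, rt
Reagents that add atoms: none
Why: Oxidative lactonisation of a 1,5-diol, in which TEMPO/PhI(OAc)2 oxidises the primary alcohol chemoselectively, the product exists as six-membered lactol 6 with the 1,5-related allylic hydroxyl and is oxidised on to the δ-lactone; no γ-lactone can form because the oxygen on C5 of the oxanone is blocked.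

**Step 6**
Reactants: 7 (3S,4S,5S,6S)-6-ethenyl-4-hydroxy-3,5-bis(naphthalen-2-ylmethoxy)oxan-2-one
Product: 8 (3S,4S,5S,6S)-4-hydroxy-3,5-bis(naphthalen-2-ylmethoxy)-6-[(E)-2-(4,4,5,5-tetramethyl-1,3,2-dioxaborolan-2-yl)ethenyl]oxan-2-one
Conditions: vinylboronic acid pinacol ester (3 equiv), RuCl2(H2IMes)(=CH-C6H4-2-OiPr) (second-generation Hoveyda–Grubbs catalyst, 5 mol%), CH2Cl2, 40 °C
Reagents that add atoms: 4,4,5,5-tetramethyl-2-vinyl-1,3,2-dioxaborolane, C=CB1OC(C)(C)C(C)(C)O1
Why: Olefin cross-metathesis of the monosubstituted alkene with the vinylboronate should give the E-alkenylboronate under thermodynamic control with loss of ethene, fixing the alkene geometry that the key step turns into the configuration of the secondary carbinol.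

**Step 7**
Reactants: 8 (3S,4S,5S,6S)-4-hydroxy-3,5-bis(naphthalen-2-ylmethoxy)-6-[(E)-2-(4,4,5,5-tetramethyl-1,3,2-dioxaborolan-2-yl)ethenyl]oxan-2-one
Product: 9 (3S,4S,5S,6S)-4-hydroxy-6-[(E)-2-(4-methoxyphenoxy)ethenyl]-3,5-bis(naphthalen-2-ylmethoxy)oxan-2-one
Conditions: 4-methoxyphenol (3 equiv), Cu(OAc)2 (2 equiv), pyridine (5 equiv), 4 Å molecular sieves, CH2Cl2, dry air, rt
Reagents that add atoms: 4-methoxyphenol, COc1ccc(O)cc1
Why: Chan–Lam oxidative C–O coupling of the alkenylboronate with the phenol at divalent copper proceeds with retention of the E geometry, the phenol outcompetes the hindered secondary hydroxyl, and the resulting aryl ether is inert to DDQ but removable with (NH4)2Ce(NO3)6.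

**Step 8**
Reactants: 9 (3S,4S,5S,6S)-4-hydroxy-6-[(E)-2-(4-methoxyphenoxy)ethenyl]-3,5-bis(naphthalen-2-ylmethoxy)oxan-2-one
Product: 13 (1R,2R,5R,6S)-6-hydroxy-2-(4-methoxyphenoxy)-1,5-bis(naphthalen-2-ylmethoxy)cyclohex-3-ene-1-carboxylic acid, via dilithium oxido enolate 10 (not isolated), via bis(trimethylsilyl) ketene acetal 11 (not isolated), via bis-silylated acid 12 (not isolated)
Conditions: LiN(iPr)2 (2.3 equiv), THF, −78 °C; Me3SiCl/Et3N (5 equiv), −78 °C → rt, then 55 °C; 1 M HCl, THF, rt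
Reagents that add atoms: none
Why: Double deprotonation (hydroxyl, then C3–H next to the lactone carbonyl) gives β-oxido enolate 10, whose oxide cannot be expelled, and silylation gives cyclic silyl ketene acetal 11; a concerted suprafacial [3,3] shift then joins C3 of the oxanone to the aryloxy-bearing vinyl carbon, breaks the allylic O1–C6 bond and moves the double bond to C6=C1′, giving 12 and, after acidic hydrolysis of both silyl groups, acid 13. The closest precedents are Ireland–Claisen ring contractions of 6-alkenyl lactones to cycloalkene carboxylic acids and ester-enolate Claisen rearrangements of glycal esters, where the new bond also forms at the oxygen-bearing enol ether carbon, a donor position that accelerates the shift. The cyclohexene closes as a six-membered carbocycle through a boat, bicyclo[2.2.2]octane-like transition state, because the C4–C5 bridge ties the two reacting termini C3 and C6 together. The quaternary centre is controlled by the C6 stereocentre of the lactone, since the alkenyl arm can reach C3 only across the ring face it occupies, so the chirality of C6 (which becomes sp2) is transferred to the new C–C bond. The secondary aryloxy-bearing centre is controlled by the E geometry of the enol ether, which in the boat array places the aryloxy group cis to the carboxyl and trans to the NAP ether on the quaternary carbon. The step needs O-silylation without β-elimination or lactone opening and a single reacting face; the ring-fixed enolate geometry, the oxido group on C4, the single enolisable position and the axial alkenyl group (the only substituent that must be axial) secure this.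

**Step 9**
Reactants: 13 (1R,2R,5R,6S)-6-hydroxy-2-(4-methoxyphenoxy)-1,5-bis(naphthalen-2-ylmethoxy)cyclohex-3-ene-1-carboxylic acid
Product: 14 (1S,2R,5R,6R)-6-(hydroxymethyl)-5-(4-methoxyphenoxy)-2,6-bis(naphthalen-2-ylmethoxy)cyclohex-3-en-1-ol
Conditions: LiAlH4 (4 equiv), THF, 0 °C → reflux; Rochelle salt work-up
Reagents that add atoms: none
Why: Hydride reduction of the hindered α-alkoxy acid to the primary alcohol should leave the isolated ring alkene and all ethers untouched, and no stereocentre changes.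

**Step 10**
Reactants: 14 (1S,2R,5R,6R)-6-(hydroxymethyl)-5-(4-methoxyphenoxy)-2,6-bis(naphthalen-2-ylmethoxy)cyclohex-3-en-1-ol
Product: 15 [(1R,2R,5R,6S)-6-hydroxy-2-(4-methoxyphenoxy)-1,5-bis(naphthalen-2-ylmethoxy)cyclohex-3-en-1-yl]methyl benzoate
Conditions: BzCl (1.1 equiv), pyridine, CH2Cl2, −30 °C → 0 °C
Reagents that add atoms: benzoyl chloride, O=C(Cl)c1ccccc1
Why: Selective benzoylation, because the primary hydroxyl is acylated much faster than the secondary one flanked by the quaternary carbon.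

**Step 11**
Reactants: 15 [(1R,2R,5R,6S)-6-hydroxy-2-(4-methoxyphenoxy)-1,5-bis(naphthalen-2-ylmethoxy)cyclohex-3-en-1-yl]methyl benzoate
Product: 16 [(1S,2R,5R,6S)-6-acetoxy-2-(4-methoxyphenoxy)-1,5-bis(naphthalen-2-ylmethoxy)cyclohex-3-en-1-yl]methyl benzoate
Conditions: Ac2O (3 equiv), pyridine, DMAP (0.1 equiv), CH2Cl2, rt
Reagents that add atoms: acetic anhydride, CC(=O)OC(C)=O
Why: DMAP-catalysed acetylation esterifies the only free hydroxyl, the hindered secondary one, while every other oxygen is blocked.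

**Step 12**
Reactants: 16 [(1S,2R,5R,6S)-6-acetoxy-2-(4-methoxyphenoxy)-1,5-bis(naphthalen-2-ylmethoxy)cyclohex-3-en-1-yl]methyl benzoate
Product: 17 [(1S,2R,5R,6S)-6-acetoxy-1,5-dihydroxy-2-(4-methoxyphenoxy)cyclohex-3-en-1-yl]methyl benzoate
Conditions: DDQ (2.5 equiv), CH2Cl2/pH 7 buffer (10:1), 0 °C → rt
Reagents that add atoms: none
Why: Oxidative cleavage of arylmethyl ethers, in which DDQ abstracts hydride from the naphthylmethyl positions and water releases the secondary allylic and the tertiary hydroxyl, while the esters, the electron-poor alkene and the aryl ether (no benzylic C–H) should remain.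

**Step 13**
Reactants: 17 [(1S,2R,5R,6S)-6-acetoxy-1,5-dihydroxy-2-(4-methoxyphenoxy)cyclohex-3-en-1-yl]methyl benzoate
Product: 18 [(1S,2R,5R,6S)-6-acetoxy-5-(benzoyloxy)-1-hydroxy-2-(4-methoxyphenoxy)cyclohex-3-en-1-yl]methyl benzoate
Conditions: BzCl (1.5 equiv), pyridine, DMAP (cat.), CH2Cl2, 0 °C
Reagents that add atoms: benzoyl chloride, O=C(Cl)c1ccccc1
Why: Selective benzoylation of the secondary allylic hydroxyl, since the tertiary hydroxyl does not react with benzoyl chloride under these conditions and the short, cold reaction limits acetyl migration.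

**Step 14**
Reactants: 18 [(1S,2R,5R,6S)-6-acetoxy-5-(benzoyloxy)-1-hydroxy-2-(4-methoxyphenoxy)cyclohex-3-en-1-yl]methyl benzoate
Product: 19 [(1S,2S,3R,6R)-2-acetoxy-3-(benzoyloxy)-1,6-dihydroxycyclohex-4-en-1-yl]methyl benzoate (CNP0160999.2)
Conditions: (NH4)2Ce(NO3)6 (3 equiv), MeCN/H2O (4:1), 0 °C
Reagents that add atoms: none
Why: Oxidative dearylation, in which the cerium salt oxidises the 4-methoxyphenyl ether to the quinone and frees the allylic alcohol with retention because the ring C–O bond is not broken; esters and alkene are inert.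

**Compound list**
1 | 1,2-O-isopropylidene-α-D-glucofuranose | O1[C@@H]2OC(C)(C)O[C@@H]2[C@@H](O)[C@H]1[C@H](O)CO | starting material
2 | 1,2-O-isopropylidene-6-O-trityl-α-D-glucofuranose | O1[C@@H]2OC(C)(C)O[C@@H]2[C@@H](O)[C@H]1[C@H](O)COC(c1ccccc1)(c1ccccc1)c1ccccc1 | intermediate
3 | 1,2-O-isopropylidene-3,5-di-O-(2-naphthylmethyl)-6-O-trityl-α-D-glucofuranose | O1[C@@H]2OC(C)(C)O[C@@H]2[C@@H](OCc2ccc3ccccc3c2)[C@H]1[C@H](OCc1ccc2ccccc2c1)COC(c1ccccc1)(c1ccccc1)c1ccccc1 | intermediate
4 | 3,5-di-O-(2-naphthylmethyl)-D-glucofuranose (anomeric mixture) | O1C(O)[C@H](O)[C@@H](OCc2ccc3ccccc3c2)[C@H]1[C@H](OCc1ccc2ccccc2c1)CO | intermediate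
5 | 1,2-dideoxy-4,6-di-O-(2-naphthylmethyl)-D-gluco-hept-1-enitol | C=C[C@H](O)[C@@H](OCc1ccc2ccccc2c1)[C@H](O)[C@H](OCc1ccc2ccccc2c1)CO | intermediate
6 | 6,7-dideoxy-2,4-di-O-(2-naphthylmethyl)-L-gulo-hept-6-enopyranose (lactol, not isolated) | C=C[C@H]1[C@@H](OCc2ccc3ccccc3c2)[C@H](O)[C@H](OCc2ccc3ccccc3c2)C(O)O1 | intermediate
7 | (3S,4S,5S,6S)-6-ethenyl-4-hydroxy-3,5-bis(naphthalen-2-ylmethoxy)oxan-2-one | C=C[C@H]1[C@@H](OCc2ccc3ccccc3c2)[C@H](O)[C@H](OCc2ccc3ccccc3c2)C(=O)O1 | intermediate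
8 | (3S,4S,5S,6S)-4-hydroxy-3,5-bis(naphthalen-2-ylmethoxy)-6-[(E)-2-(4,4,5,5-tetramethyl-1,3,2-dioxaborolan-2-yl)ethenyl]oxan-2-one | CC1(C)OB(/C=C/[C@H]2[C@@H](OCc3ccc4ccccc4c3)[C@H](O)[C@H](OCc3ccc4ccccc4c3)C(=O)O2)OC1(C)C | intermediate
9 | (3S,4S,5S,6S)-4-hydroxy-6-[(E)-2-(4-methoxyphenoxy)ethenyl]-3,5-bis(naphthalen-2-ylmethoxy)oxan-2-one | COc1ccc(O/C=C/[C@H]2[C@@H](OCc3ccc4ccccc4c3)[C@H](O)[C@H](OCc3ccc4ccccc4c3)C(=O)O2)cc1 | intermediate
10 | dilithium salt of 9 deprotonated at the 4-hydroxyl and at C3 (4-oxido lactone enolate, not isolated) | COc1ccc(O/C=C/[C@H]2[C@@H](OCc3ccc4ccccc4c3)[C@H]([O-])C(OCc3ccc4ccccc4c3)=C([O-])O2)cc1.[Li+].[Li+] | intermediate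
11 | 6-[(E)-2-(4-methoxyphenoxy)ethenyl]-3,5-bis(naphthalen-2-ylmethoxy)-2,4-bis(trimethylsilyloxy)-5,6-dihydro-4H-pyran, configuration of 9 at C4, C5 and C6 (silyl ketene acetal, not isolated) | COc1ccc(O/C=C/[C@H]2[C@@H](OCc3ccc4ccccc4c3)[C@H](O[Si](C)(C)C)C(OCc3ccc4ccccc4c3)=C(O[Si](C)(C)C)O2)cc1 | intermediate
12 | trimethylsilyl ester of 13 with the 6-hydroxyl as trimethylsilyl ether (not isolated) | C[Si](C)(C)O[C@H]1[C@H](OCc2ccc3ccccc3c2)C=C[C@@H](Oc2ccc(OC)cc2)[C@@]1(OCc1ccc2ccccc2c1)C(=O)O[Si](C)(C)C | intermediate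
13 | (1R,2R,5R,6S)-6-hydroxy-2-(4-methoxyphenoxy)-1,5-bis(naphthalen-2-ylmethoxy)cyclohex-3-ene-1-carboxylic acid | O[C@H]1[C@H](OCc2ccc3ccccc3c2)C=C[C@@H](Oc2ccc(OC)cc2)[C@@]1(OCc1ccc2ccccc2c1)C(=O)O | intermediate
14 | (1S,2R,5R,6R)-6-(hydroxymethyl)-5-(4-methoxyphenoxy)-2,6-bis(naphthalen-2-ylmethoxy)cyclohex-3-en-1-ol | O[C@H]1[C@H](OCc2ccc3ccccc3c2)C=C[C@@H](Oc2ccc(OC)cc2)[C@@]1(OCc1ccc2ccccc2c1)CO | intermediate
15 | [(1R,2R,5R,6S)-6-hydroxy-2-(4-methoxyphenoxy)-1,5-bis(naphthalen-2-ylmethoxy)cyclohex-3-en-1-yl]methyl benzoate | O[C@H]1[C@H](OCc2ccc3ccccc3c2)C=C[C@@H](Oc2ccc(OC)cc2)[C@@]1(OCc1ccc2ccccc2c1)COC(=O)c1ccccc1 | intermediate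
16 | [(1S,2R,5R,6S)-6-acetoxy-2-(4-methoxyphenoxy)-1,5-bis(naphthalen-2-ylmethoxy)cyclohex-3-en-1-yl]methyl benzoate | CC(=O)O[C@H]1[C@H](OCc2ccc3ccccc3c2)C=C[C@@H](Oc2ccc(OC)cc2)[C@@]1(OCc1ccc2ccccc2c1)COC(=O)c1ccccc1 | intermediate
17 | [(1S,2R,5R,6S)-6-acetoxy-1,5-dihydroxy-2-(4-methoxyphenoxy)cyclohex-3-en-1-yl]methyl benzoate | CC(=O)O[C@H]1[C@H](O)C=C[C@@H](Oc2ccc(OC)cc2)[C@@]1(O)COC(=O)c1ccccc1 | intermediate
18 | [(1S,2R,5R,6S)-6-acetoxy-5-(benzoyloxy)-1-hydroxy-2-(4-methoxyphenoxy)cyclohex-3-en-1-yl]methyl benzoate | CC(=O)O[C@H]1[C@H](OC(=O)c2ccccc2)C=C[C@@H](Oc2ccc(OC)cc2)[C@@]1(O)COC(=O)c1ccccc1 | intermediate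
19 | [(1S,2S,3R,6R)-2-acetoxy-3-(benzoyloxy)-1,6-dihydroxycyclohex-4-en-1-yl]methyl benzoate | CC(=O)O[C@H]1[C@H](OC(=O)c2ccccc2)C=C[C@@H](O)[C@@]1(O)COC(=O)c1ccccc1 | target

**Step count and risks**
Total steps: 14. Longest linear sequence: 14 (fully linear from 1).

Steps most likely to fail:

1. Step 8 (key step). The enolate may expel the oxygen on C4 or open by retro-aldol before it is silylated, or the silyl ketene acetal may decompose before it reaches the boat geometry. The fallback is an enolate-free thermal Claisen rearrangement of the corresponding cyclic enol ether. It sets out from 9: Et3SiOTf/2,6-lutidine gives the 4-O-triethylsilyl lactone F1, and iBu2AlH (CH2Cl2, −78 °C) reduces it to the lactol F2. Mesylation and elimination (MsCl, Et3N, then DBU) give the 5-(naphthylmethoxy)-3,4-dihydro-2H-pyran F3, whose ring enol ether and 2-aryloxyvinyl arm form an allyl vinyl ether. Heating (o-dichlorobenzene, 190 °C, trace Et3N) should give, through the same boat array, the cyclohexenecarbaldehyde F4. NaBH4 (MeOH, 0 °C) gives the silyl-protected alcohol F5, and PPTS/MeOH removes the silyl group to rejoin the route at 14.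

2. Step 7. Transmetalation of the pinacol boronate to copper may be slow, so that protodeboronation or oxidative homocoupling dominates, or the phenoxide may attack the lactone. The fallback changes from oxidative boron coupling to halide substitution. It sets out from 8: ipso-iododeboronation with N-iodosuccinimide (MeCN, dark, rt), expected to proceed with retention, gives the (E)-alkenyl iodide F6. Ullmann-type vinylation of 4-methoxyphenol (CuI 10 mol%, N,N-dimethylglycine, K3PO4, dioxane, 70 °C) then gives 9, where the route is rejoined.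

3. Step 4. The tri-alkoxide may aggregate and olefinate incompletely, or base may epimerise or cleave the α-hydroxy aldehyde. The fallback carries O6 as a silyl ether so that only one hydroxyl beside the lactol is free during olefination. It sets out from 1: tBuPh2SiCl/imidazole (DMF) gives the 6-O-silyl ether F7, and NaH/2-(bromomethyl)naphthalene gives the bis-NAP ether F8. TFA/H2O (4:1, 0 °C) hydrolyses only the acetal to give lactol F9, and Wittig methylenation (Ph3PCH3Br, KOtBu, THF) gives the heptenitol silyl ether F10. Bu4NF (THF) removes the silyl group to rejoin the route at 5.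

**Further compounds**
F1 | step 8 | 4-O-triethylsilyl ether of 9 | COc1ccc(O/C=C/[C@H]2[C@@H](OCc3ccc4ccccc4c3)[C@H](O[Si](CC)(CC)CC)[C@H](OCc3ccc4ccccc4c3)C(=O)O2)cc1
F2 | step 8 | lactol from F1 (oxan-2-ol, anomeric mixture) | COc1ccc(O/C=C/[C@H]2[C@@H](OCc3ccc4ccccc4c3)[C@H](O[Si](CC)(CC)CC)[C@H](OCc3ccc4ccccc4c3)C(O)O2)cc1
F3 | step 8 | 2-[(E)-2-(4-methoxyphenoxy)ethenyl]-3,5-bis(naphthalen-2-ylmethoxy)-4-(triethylsilyloxy)-3,4-dihydro-2H-pyran, configuration of 9 at C2, C3 and C4 | COc1ccc(O/C=C/[C@H]2[C@@H](OCc3ccc4ccccc4c3)[C@H](O[Si](CC)(CC)CC)C(OCc3ccc4ccccc4c3)=CO2)cc1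
F4 | step 8 | 2-(4-methoxyphenoxy)-1,5-bis(naphthalen-2-ylmethoxy)-6-(triethylsilyloxy)cyclohex-3-ene-1-carbaldehyde, configuration as in 13 | CC[Si](CC)(CC)O[C@H]1[C@H](OCc2ccc3ccccc3c2)C=C[C@@H](Oc2ccc(OC)cc2)[C@@]1(OCc1ccc2ccccc2c1)C=O
F5 | step 8 | triethylsilyl ether of 14 at the secondary hydroxyl | CC[Si](CC)(CC)O[C@H]1[C@H](OCc2ccc3ccccc3c2)C=C[C@@H](Oc2ccc(OC)cc2)[C@@]1(OCc1ccc2ccccc2c1)CO
F6 | step 7 | (3S,4S,5S,6S)-4-hydroxy-6-[(E)-2-iodoethenyl]-3,5-bis(naphthalen-2-ylmethoxy)oxan-2-one | I/C=C/[C@H]1[C@@H](OCc2ccc3ccccc3c2)[C@H](O)[C@H](OCc2ccc3ccccc3c2)C(=O)O1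
F7 | step 4 | 6-O-(tert-butyldiphenylsilyl)-1,2-O-isopropylidene-α-D-glucofuranose | O1[C@@H]2OC(C)(C)O[C@@H]2[C@@H](O)[C@H]1[C@H](O)CO[Si](c1ccccc1)(c1ccccc1)C(C)(C)C
F8 | step 4 | 6-O-(tert-butyldiphenylsilyl)-1,2-O-isopropylidene-3,5-di-O-(2-naphthylmethyl)-α-D-glucofuranose | O1[C@@H]2OC(C)(C)O[C@@H]2[C@@H](OCc2ccc3ccccc3c2)[C@H]1[C@H](OCc1ccc2ccccc2c1)CO[Si](c1ccccc1)(c1ccccc1)C(C)(C)C
F9 | step 4 | 6-O-(tert-butyldiphenylsilyl)-3,5-di-O-(2-naphthylmethyl)-D-glucofuranose (anomeric mixture) | O1C(O)[C@H](O)[C@@H](OCc2ccc3ccccc3c2)[C@H]1[C@H](OCc1ccc2ccccc2c1)CO[Si](c1ccccc1)(c1ccccc1)C(C)(C)C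
F10 | step 4 | 7-O-(tert-butyldiphenylsilyl)-1,2-dideoxy-4,6-di-O-(2-naphthylmethyl)-D-gluco-hept-1-enitol | C=C[C@H](O)[C@@H](OCc1ccc2ccccc2c1)[C@H](O)[C@H](OCc1ccc2ccccc2c1)CO[Si](c1ccccc1)(c1ccccc1)C(C)(C)C
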